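Follow the intermediate and ask which exit takes it.

substrate 0.44 M (fed, over 50 s); partner 0.528 M; catalyst 48 mM; time 40 min

    substrate + catalyst ⇌ catalyst + intermediate (K1 = 9.21, k1 = 0.598 L mol⁻¹ s⁻¹)
    partner + catalyst + intermediate → catalyst + product (k2 = 0.825 L² mol⁻² s⁻¹)
    intermediate → decomposed reagent (k3 = 0.0118 s⁻¹)

- the state of affairs at 40 min: stopped, and by what, or still going (all of the substrate has reacted / no working catalyst is left / forward and back rates have come level / the partner has run out first / it is still moving)
- how much product there is at 40 min, in percent of the substrate charged

- the reaction counts as stopped when no species that holds the substrate changes by six tenths of a point or more over the second half of the time
- run time (flask): 40 min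

Two chemists argue about this flask, and they agree on its end. The forward half-life of the substrate, 0.40 min, is far shorter than the run. Decomposition alone gives the intermediate a half-life of 0.979 min, also far shorter than the run. The catalyst stands on both sides of its steps. Both chemists therefore expect the substrate to have reacted by the end.

They part over the yield. The intermediate has two one-way exits, the partner step and decomposition; its way back to substrate only returns it. Both exits are first order in the intermediate, with the catalyst held constant. Their ratio needs one number, 0.298 M, written B*. B* is the break-even partner: the partner concentration at which the partner step and decomposition remove the intermediate equally fast. At partner concentration B, the share going to product (the selectivity) is B/(B+B*).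

The first chemist takes the charged partner and gets 63.9%. He holds that share for the whole run, since the partner charge is larger than the substrate charge.

The second chemist objects that each product uses one partner. At the first chemist's share, the partner would fall to 0.247 M, which is below B*. The share there is 45.3%. I side with the second chemist and average the two shares, which gives 54.6%.

The forecast takes the same side. Its end is: all of the substrate has reacted. Its product is 56.7%, higher than my average. Its share “falls as the partner is used”.

In the simulation the end is: all of the substrate has reacted. The product is 56.7%, lower than the first chemist's frozen share. The partner ends at 0.279 M, which is 53% of its charge and below B*. At that partner concentration, B/(B+B*) is 48.3%. The frozen share misses this flask by 7.2 percentage points. The neighbour flask, with 0.012 M of catalyst, has a B* of 1.19 M, above its partner charge. Its partner ends at 77% of its charge, and there the first chemist's frozen share of 30.7% stands within 2.7 points of the product, 28.0%.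

Its constants belong to no real substance; what happens was integrated by code.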